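The runs were generated by integration for substances that don't exist; noise was put on by code.

In a one-step world, starting material meets partner, makes target, and nothing else happens.

| setting | north-east | red | grey | teal | blue |
|---|---|---|---|---|---|
| starting material | 0.45 M | 0.30 M | 0.30 M | 0.30 M | 0.30 M |
| partner | 0.33 M | 0.330 M | 0.330 M | 0.330 M | 0.330 M |
| second substrate | 0.15 M | 0.150 M | 0.150 M | 0.150 M | 0.150 M |
| third substrate | 0.30 M | 0.300 M | 0.300 M | 0.300 M | 0.300 M |
| protic impurity | 0.015 M | 0.0150 M | 0.0150 M | 0.0150 M | 0.0150 M |
| temperature | 70 °C | 70 °C | 45 °C | 95 °C | 120 °C |
| remark | run made earlier |  |  |  |  |
| time |  | 4.0 min | 4.0 min | 4.0 min | 4.0 min |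

- north-east (time / s: target / %, starting material / %): 10.0: 9, 89; 25.0: 21, 75; 50.0: 35, 64; 80.0: 43, 59

(standard deviation of a reading: 2 percentage points)

* which flask leads in amount of target, in percent of the starting material charged ("all alike" within 1.5 percentage points) (red / grey / teal / blue / all alike)
* how much target is there at the end, in percent of the starting material charged: red
* how much target is there at the end, in percent of the starting material charged: grey
* how much target is there at the end, in percent of the starting material charged: teal
* how much target is there at the end, in percent of the starting material charged: blue

- the earlier runs do not show what temperature does; that part of a forecast is a guess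

One chemist defends that world. She lets the protic impurity spend 0.0150 M of partner at once, which leaves 0.315 M against 0.30 M of starting material in the four new flasks. The two fall one for one, so their gap of 0.0150 M stays frozen. Because that gap is far smaller than the charge, she sets [partner] equal to [starting material]. The reciprocal of [starting material] then grows evenly with time, and the converted fraction is D over one plus D.

The last north-east reading, 43% at 80.0 s, put through the unequal-charge form of the same law, gives a rate constant of 0.0362 /M/s, a reading with its scatter. Here D is the dose, rate constant times starting concentration times time, the dimensionless clock of the integrated second-order law. For red it is 2.60, so she expects 72.2%.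

Temperature is a guess, so she takes a factor of 4 in dose for each step of the series. Grey then gets 0.651 and 39.4%, teal 91.2%, and blue 97.7%, so blue leads.

The other chemist made the forecast, and she expects some partner to go to the other substrates as well. Her forecast is 65% for red, 37% for grey, 78% for teal and 74% for blue, with teal leading. Her grey stands below the dose reckoning of 39.4%, though she too takes the constant as “about four times lower at 45 °C”.

The simulation gives 69.1% for red, 30.8% for grey, 76.2% for teal and 71.3% for blue, and teal leads. Blue ends below teal, and teal ends below the one-step 91.2%, so the forecast wins the order, though its grey is 6.2 percentage points too high.

    partner + protic impurity → quenched reagent (k = 3.03 /M/s, Ea = 65.0 kJ/mol)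
    starting material + partner → target (k = 0.0378 /M/s, Ea = 67.0 kJ/mol)
    second substrate + partner → second product (k = 0.00967 /M/s, Ea = 81.0 kJ/mol)
    third substrate + partner → third product (k = 0.00146 /M/s, Ea = 87.0 kJ/mol)
    2 starting material → homo dimer (k = 4.22 × 10⁻⁵ /M/s, Ea = 86.0 kJ/mol)
    (constants at 70 °C)

The one-step view keeps its region in grey, where second product stands at 0.00931 M against 0.0924 M of target at 4.00 min, less. In grey the half-life of starting material by the target path at 1.62 min is 7.3 min, longer than the run, while that of second substrate by its own path, taken later at 4.00 min, is 53 min, longer still. Read back from its result, grey's dose is 0.445, which puts red's reckoned dose 5.84 times above it, against the guessed 4 times. Grey read at 1.5 min then has dose 0.167, which gives 14.3% of target, and the computed flask holds 14.5% of target.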